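**Assumption:** the target has no stereocentre and no stereogenic double bond, so it is one achiral compound and no stereocontrol is needed.

## Retrosynthetic overview

1. Target 6 is a depside. Disconnect the aryl ester C(acyl)–O bond to give acid 4 and phenol 1.
2. Acid 4 comes from methyl ester 2 by saponification, and 2 comes from 1 by chlorination at its only free ring position (C5).
3. Both halves therefore derive from one cheap material, methyl 2,4-dihydroxy-3,6-dimethylbenzoate (atraric acid, 1).
4. No ring is built: both benzene rings are bought intact. The only ring formed is the transient boron heterocycle 5 during the coupling.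

## Route

**Step 1**
Reactants: 1 methyl 2,4-dihydroxy-3,6-dimethylbenzoate (atraric acid)
Product: 2 methyl 5-chloro-2,4-dihydroxy-3,6-dimethylbenzoate
Conditions: SO2Cl2 (1.05 equiv), Et2O–CH2Cl2, 0 °C to rt, 2 h
Reagents that add atoms: sulfuryl chloride, O=S(=O)(Cl)Cl
Why: Electrophilic aromatic chlorination (SEAr): C5 is the only unsubstituted ring carbon and is activated ortho to the 4-OH and para to the 2-OH, so one equivalent of SO2Cl2 gives the monochloride and leaves the ester and phenols untouched; no stereocentre is formed.

**Step 2**
Reactants: 2 methyl 5-chloro-2,4-dihydroxy-3,6-dimethylbenzoate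
Product: 4 5-chloro-2,4-dihydroxy-3,6-dimethylbenzoic acid, via tripotassium carboxylate-bisphenoxide 3 (not isolated)
Conditions: KOH (6 equiv), DMSO–H2O 4:1, 80 °C, Ar, 8 h; then 2 M HCl, 0 °C, pH 2, cold filtration
Reagents that add atoms: potassium hydroxide, [K+].[OH-]
Why: Ester saponification (BAc2) of an orsellinate-type ester, which needs heat but runs cleanly in aqueous DMSO; the aryl chloride is inert on this electron-rich ring, the polyanion 3 resists decarboxylation, and cold acidification avoids protodecarboxylation of the free acid.

**Step 3**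
Reactants: 4 5-chloro-2,4-dihydroxy-3,6-dimethylbenzoic acid; 1 methyl 2,4-dihydroxy-3,6-dimethylbenzoate (1.3 equiv)
Product: 6 methyl 4-[(5-chloro-2,4-dihydroxy-3,6-dimethylbenzoyl)oxy]-2-hydroxy-3,6-dimethylbenzoate, via cyclic acyloxyboron anhydride 5 (not isolated)
Conditions: 3,5-(CF3)2C6H3B(OH)2 (10 mol%), DMAPO (10 mol%), PhF, reflux (85 °C) through 4 Å MS (Soxhlet), Ar, 24 h, 4 added in three portions; aq. NH4Cl work-up
Reagents that add atoms: none
Why: Proposed new method: a protecting-group-free, boronic acid/DMAPO co-catalysed dehydrative depside coupling, in which the salicylic acid unit of 4 condenses with the arylboronic acid to the planar cyclic mixed anhydride 5, which activates the carboxyl as an acyloxyboron, locks the C=O coplanar with the arene so the 6-methyl no longer blocks nucleophilic approach (the reason benzodioxinones of 6-substituted salicylates open readily), and masks the 2-OH and shuts down decarboxylation, after which DMAPO relays the acyl group to the 4-OH of 1 (its 2-OH is hydrogen-bonded to the ester and flanked on both sides, and the 4-OH of 4 is flanked by CH3 and Cl, so neither competes), while sieves remove water and drive turnover; the closest known reaction type is arylboronic acid/DMAPO-catalysed dehydrative amidation through acyloxyboron intermediates, which has not been shown for aryl ester formation from an unprotected dihydroxybenzoic acid.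

## Compound list

1 | methyl 2,4-dihydroxy-3,6-dimethylbenzoate (atraric acid) | COC(=O)c1c(C)cc(O)c(C)c1O | starting material
2 | methyl 5-chloro-2,4-dihydroxy-3,6-dimethylbenzoate | COC(=O)c1c(C)c(Cl)c(O)c(C)c1O | intermediate
3 | tripotassium 5-chloro-3,6-dimethyl-2,4-dioxidobenzoate | [K+].[K+].[K+].[O-]C(=O)c1c(C)c(Cl)c([O-])c(C)c1[O-] | intermediate (not isolated)
4 | 5-chloro-2,4-dihydroxy-3,6-dimethylbenzoic acid | OC(=O)c1c(C)c(Cl)c(O)c(C)c1O | intermediate
5 | 2-[3,5-bis(trifluoromethyl)phenyl]-6-chloro-7-hydroxy-5,8-dimethyl-4H-1,3,2-benzodioxaborinin-4-one | O=C1OB(c2cc(C(F)(F)F)cc(C(F)(F)F)c2)Oc2c(C)c(O)c(Cl)c(C)c12 | intermediate (not isolated)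
6 | methyl 4-[(5-chloro-2,4-dihydroxy-3,6-dimethylbenzoyl)oxy]-2-hydroxy-3,6-dimethylbenzoate | COC(=O)c1c(C)cc(OC(=O)c2c(C)c(Cl)c(O)c(C)c2O)c(C)c1O | target

## Summary

Total step count: 3. Longest linear sequence: 3 (1 → 2 → 4 → 6); compound 1 is used a second time as the coupling partner in step 3.

## Steps most likely to fail, with fallbacks

**Step 3, the proposed new coupling (highest risk).** The catalyst may not turn over, or phenol attack on 5 may be too slow. The fallback is the classical protected depside synthesis. It sets out from 2 and comes back to the route at 6. Both phenols of 2 are benzylated (BnBr, K2CO3, DMF, 70 °C) to give methyl 2,4-bis(benzyloxy)-5-chloro-3,6-dimethylbenzoate F1. Saponification (KOH, DMSO–H2O, 90 °C) gives 2,4-bis(benzyloxy)-5-chloro-3,6-dimethylbenzoic acid F2. Condensation with 1 using trifluoroacetic anhydride in toluene at rt acylates only the unhindered 4-OH and gives methyl 4-{[2,4-bis(benzyloxy)-5-chloro-3,6-dimethylbenzoyl]oxy}-2-hydroxy-3,6-dimethylbenzoate F3. Debenzylation with BCl3 and pentamethylbenzene (CH2Cl2, −78 °C), which spares the aryl chloride and the depside ester, gives 6.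

**Step 2, hydrolysis of the hindered ester.** The hydrolysis may be slow, or the acid may decarboxylate on work-up. The fallback accepts the decarboxylation and rebuilds the carboxyl group. It sets out from 2 and comes back at 4. Forcing hydrolysis (20% aq. NaOH, reflux, N2; then dilute H2SO4, 90 °C until CO2 evolution stops) gives 4-chloro-2,5-dimethylbenzene-1,3-diol F4. Kolbe–Schmitt carboxylation (KHCO3, CO2, glycerol, 125 °C; cold acidification) then installs the carboxyl at the only free ring carbon and gives 4.

**Step 1, monochlorination.** Excess reagent could cause ipso-chlorination to dienones or oxidation of the electron-rich ring. The fallback separates C–H functionalisation from chlorine introduction. It sets out from 1 and comes back at 2. Mild iodination (NIS, MeCN, 0 °C to rt) gives methyl 2,4-dihydroxy-5-iodo-3,6-dimethylbenzoate F5. Copper-mediated aromatic halogen exchange (CuCl, 3 equiv, DMF, 130 °C, Ar) then gives 2.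

## Further compounds

F1 | step 3 | methyl 2,4-bis(benzyloxy)-5-chloro-3,6-dimethylbenzoate | COC(=O)c1c(C)c(Cl)c(OCc2ccccc2)c(C)c1OCc1ccccc1
F2 | step 3 | 2,4-bis(benzyloxy)-5-chloro-3,6-dimethylbenzoic acid | OC(=O)c1c(C)c(Cl)c(OCc2ccccc2)c(C)c1OCc1ccccc1
F3 | step 3 | methyl 4-{[2,4-bis(benzyloxy)-5-chloro-3,6-dimethylbenzoyl]oxy}-2-hydroxy-3,6-dimethylbenzoate | COC(=O)c1c(C)cc(OC(=O)c2c(C)c(Cl)c(OCc3ccccc3)c(C)c2OCc2ccccc2)c(C)c1O
F4 | step 2 | 4-chloro-2,5-dimethylbenzene-1,3-diol | Cc1cc(O)c(C)c(O)c1Cl
F5 | step 1 | methyl 2,4-dihydroxy-5-iodo-3,6-dimethylbenzoate | COC(=O)c1c(C)c(I)c(O)c(C)c1O
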